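**The number.** 33.3 %: take this as the crossing level, the summer L reading at which the summer run has dissolved as much as this flask holds.

- summer: L 3.0 × 10⁻⁴ M; Z 0.077 mM (held); run made earlier
- flask: L 2.0 × 10⁻⁴ M; Z 0.077 mM (held); time 12 min

summer run (percent of the L charged)

| time / min | J / % | L / % |
|---|---|---|
| 0.417 | 5.0 | 57.4 |
| 1.33 | 7.2 | 25.9 |
| 2.50 | 6.5 | 0.3 |
| 4.00 | 0.4 | 0 |

(each reading ± 0.3 percentage points)

- the best time, 12 min at the latest, for J
- the amount of J, in percent of the L charged, at that time

- given per volume of solution although it is solid: L
- at the start none of G is dissolved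
- steps thought possible: J -> X; Z <-> G; L <-> D; D + 2 G -> Q; D + G -> J
- at the start none of L is in solution

**Its meaning.** Read the summer run. J still stood at 6.5 % with L at 0.3 %, then dropped to 0.4 % by 4.00 min. So treat the end of the solid as the crossing. Assume this flask dissolves L as the summer run did while solid lasts.

**The reading.** Interpolate summer L: it meets the level at 1.11 min. Rescale summer J there to the smaller charge: 10.0 %.

**The test.** One number gives the time, not the height. J may bend between readings, and the later reading rescales to 10.8 %. Expect a height between these.

**The forecast.** It says 1.1 min and 10.3 %, reasoning that “absolute J should follow the summer curve while solid remains”. Its height stands above my interpolated 10.0 %.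

**The flask.** It gives 1.13 min and 10.8 %.

    J → X (k = 0.0710 s⁻¹)
    Z ⇌ G, rate k2*(csat - [G]) (kL = 0.0290 s⁻¹)
    L ⇌ D, rate k3*(cs3 - [D]) while solid is left; crystals form when [D] > cs3 (solubility = 0.0950 mM, k = 0.660 s⁻¹)
    D + 2 G → Q (k = 1.50 × 10⁷ M⁻² s⁻¹)
    D + G → J (k = 1500 M⁻¹ s⁻¹)

**What ran.** In this flask L dissolved beside the forming of J; at 1.13 min, next to the crossing at 1.11 min, solid L stood at 0 % and D at 45.6 %. After that D went on into J and Q while J passed into X, and at 6.00 min the L charge, the limiting reagent, stood as X at 87.4 % and Q at 12.6 %. A neighbour flask with 1.2 × 10⁻⁴ M of L has the level 60.0 %, above the first summer L reading; the first summer J reading, taken past that level, rescales to 12.5 %, and that neighbour flask reached 15.1 %.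

The runs are calculated on assumed constants, and the scatter is random.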